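**Retrosynthetic overview**
- The strategy rests on ring C: a benzene ring substituted 1,4 by the diaryl ether oxygen (bound to C3 of ring B) and by the benzylic carbon of the CH2CH2 bridge to ring D. A 2-pyrone acylated at C5 gives exactly this O/C para pattern with a terminal alkynyl ether once CO2 is lost.
- Last disconnection: the bridge CH2 next to ring C is traced back to a ketone and the two phenols to benzyl ethers, all taken down in one hydrogenation of a deoxybenzoin.
- Key disconnection: ring C of that deoxybenzoin is opened to an aryl ethynyl ether carrying rings A and B (the ether oxygen already on the alkyne) and a 5-(arylacetyl)-2-pyrone carrying ring D. Rings A, B and D are bought; ring C is the only ring formed.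
- The ynol ether comes from 4-(benzyloxy)-3-hydroxybenzaldehyde by Wittig olefination, diimide reduction, O-dichlorovinylation with trichloroethylene and elimination. The acylpyrone comes from coumalyl chloride and a benzylzinc bromide by Negishi acylation.

Key step: step 9

Remark: the target has no stereocentre and no stereogenic double bond, so it is achiral and the route needs no stereocontrol. The E/Z mixture formed in step 1 is erased in step 2.

**Step 1**
Reactants: 1 4-(benzyloxy)-3-hydroxybenzaldehyde; 2 (3-methoxybenzyl)triphenylphosphonium chloride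
Product: 4 2-(benzyloxy)-5-[2-(3-methoxyphenyl)ethenyl]phenol (E/Z mixture), via benzylidene phosphorane 3 (not isolated)
Conditions: 2 (1.3 equiv), t-BuOK (2.5 equiv), THF, 0 °C; then 1, 0 °C → rt; aq. NH4Cl
Reagents that add atoms: none
Why: Wittig olefination by the semi-stabilised benzylidene ylide; the extra base holds the phenol as its potassium salt, which sits meta to the formyl group and so leaves it electrophilic, and the alkene geometry is irrelevant because the double bond is reduced next.

**Step 2**
Reactants: 4 2-(benzyloxy)-5-[2-(3-methoxyphenyl)ethenyl]phenol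
Product: 5 2-(benzyloxy)-5-[2-(3-methoxyphenyl)ethyl]phenol
Conditions: TsNHNH2 (5 equiv), NaOAc (5 equiv), DME/H2O, reflux
Reagents that add atoms: none
Why: Diimide reduction: diimide released from the sulfonyl hydrazide transfers H2 in a concerted syn fashion to the stilbene C=C only and, unlike hydrogenation over Pd, leaves the O-benzyl ether intact.

**Step 3**
Reactants: 5 2-(benzyloxy)-5-[2-(3-methoxyphenyl)ethyl]phenol; 6 trichloroethylene
Product: 8 1-(benzyloxy)-2-{[(E)-1,2-dichloroethenyl]oxy}-4-[2-(3-methoxyphenyl)ethyl]benzene, via dichloroacetylene 7 (not isolated)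
Conditions: 6 (2 equiv), K2CO3 (3 equiv), DMF, 70 °C
Reagents that add atoms: none
Why: Carbonate eliminates HCl from trichloroethylene to dichloroacetylene, to which the phenoxide adds in an anti sense to give the (E)-1,2-dichlorovinyl ether, an established O-vinylation of phenols.

**Step 4**
Reactants: 8 1-(benzyloxy)-2-{[(E)-1,2-dichloroethenyl]oxy}-4-[2-(3-methoxyphenyl)ethyl]benzene
Product: 11 1-(benzyloxy)-2-(ethynyloxy)-4-[2-(3-methoxyphenyl)ethyl]benzene, via aryl chloroethynyl ether 9 (not isolated), via lithium aryloxyacetylide 10 (not isolated)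
Conditions: n-BuLi (2.3 equiv), THF, −78 → −40 °C; then H2O, −78 °C → rt; quick filtration through Et3N-deactivated silica, used at once
Reagents that add atoms: none
Why: The known dichlorovinyl ether route to ynol ethers: the first equivalent of n-BuLi effects β-elimination of HCl to the chloroalkynyl ether, the second a chlorine–lithium exchange to the acetylide, which water protonates at carbon; at −78 °C neither ortho-lithiation nor Wittig rearrangement of the benzyl ether should compete.

**Step 5**
Reactants: 12 3-(benzyloxy)benzyl alcohol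
Product: 13 1-(benzyloxy)-3-(bromomethyl)benzene
Conditions: PBr3 (0.4 equiv), CH2Cl2, 0 °C
Reagents that add atoms: phosphorus tribromide, BrP(Br)Br
Why: SN2 bromination of a primary benzylic alcohol through its phosphite ester; the aryl benzyl ether is inert to PBr3 at 0 °C.

**Step 6**
Reactants: 13 1-(benzyloxy)-3-(bromomethyl)benzene
Product: 14 [3-(benzyloxy)benzyl]zinc bromide (THF solution, titrated with I2)
Conditions: Zn dust (1.5 equiv, activated), LiCl (1.5 equiv), THF, rt
Reagents that add atoms: zinc, [Zn]
Why: LiCl-promoted direct insertion of zinc into the benzylic C–Br bond at room temperature gives the benzylzinc halide with little Wurtz homocoupling.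

**Step 7**
Reactants: 15 coumalic acid (2-oxo-2H-pyran-5-carboxylic acid)
Product: 16 coumalyl chloride (2-oxo-2H-pyran-5-carbonyl chloride)
Conditions: SOCl2, cat. DMF, reflux; evaporate, use crude
Reagents that add atoms: thionyl chloride, O=S(Cl)Cl
Why: Standard acid chloride formation through the chlorosulfite; coumalyl chloride is a known, isolable compound and the pyrone ring tolerates SOCl2.

**Step 8**
Reactants: 14 [3-(benzyloxy)benzyl]zinc bromide; 16 coumalyl chloride
Product: 17 5-{[3-(benzyloxy)phenyl]acetyl}-2H-pyran-2-one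
Conditions: Pd(PPh3)4 (5 mol %), THF, 0 °C → rt, slow addition of 14 (1.05 equiv) to 16
Reagents that add atoms: none
Why: Negishi acylation (oxidative addition of Pd(0) into the acyl C–Cl bond, benzyl transfer from zinc, reductive elimination) forms the ketone, and the weakly basic, weakly nucleophilic organozinc should spare the electrophilic pyrone ring and the acidic CH2 of the product.

**Step 9**
Reactants: 11 1-(benzyloxy)-2-(ethynyloxy)-4-[2-(3-methoxyphenyl)ethyl]benzene; 17 5-{[3-(benzyloxy)phenyl]acetyl}-2H-pyran-2-one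
Product: 19 2-[3-(benzyloxy)phenyl]-1-(4-{2-(benzyloxy)-5-[2-(3-methoxyphenyl)ethyl]phenoxy}phenyl)ethan-1-one, via bicyclic lactone cycloadduct 18 (not isolated)
Conditions: 11 (1.5 equiv), toluene, 90–110 °C, sealed tube, Ar
Reagents that add atoms: none
Why: Proposed new method: the electron-poor diene C3=C4–C5=C6 of pyrone 17, its LUMO lowered by the lactone carbonyl and the 5-acyl group, should add the electron-rich alkyne of 11 in an asynchronous inverse-electron-demand [4+2] cycloaddition in which the nucleophilic terminal CH bonds to C6 (β to the acyl carbonyl, δ to the lactone carbonyl) ahead of the oxygen-bearing alkyne carbon bonding to C3, giving the 2-oxabicyclo[2.2.2]octadienone 18, which then expels CO2 by retro-[4+2] and delivers the arene with no oxidant because the 2π partner is already at the alkyne oxidation level. The closest known reaction type is the thermal Diels–Alder/decarboxylation benzannulation of coumalate esters with alkynes, enol ethers, ketene acetals and ynamines to para-substituted benzoates; new here are an aryl ethynyl ether as the 2π partner and a 5-ketone in place of the 5-ester. Ring C is closed by intermolecular [4+2] cycloaddition (bonds C6–CH and C3–C(OAr)) followed by cycloreversion that removes the O1–C2 bridge, so its six carbons are pyrone C3–C6 plus the two alkyne carbons. No stereocentre is created in 19, and the two bridgehead centres of racemic 18 vanish on aromatisation. The step needs para rather than meta regiochemistry and [4+2] periselectivity over hetero-Diels–Alder addition to the O=C–C5=C6 enone or [2+2] addition; the matched polarisation (largest LUMO coefficient at C6, largest HOMO coefficient at the terminal alkyne carbon) secures the first, only the C3/C6 adduct can drain irreversibly to an aromatic ring by CO2 loss, and an aryl ynol ether has no sp3 C–H β to oxygen and so cannot fragment to a ketene by retro-ene on heating.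

**Step 10**
Reactants: 19 2-[3-(benzyloxy)phenyl]-1-(4-{2-(benzyloxy)-5-[2-(3-methoxyphenyl)ethyl]phenoxy}phenyl)ethan-1-one
Product: 20 2-{4-[2-(3-hydroxyphenyl)ethyl]phenoxy}-4-[2-(3-methoxyphenyl)ethyl]phenol (target, CNP0225725.0)
Conditions: H2 (4 atm), 10% Pd/C, EtOAc/AcOH, cat. HClO4, 40–50 °C
Reagents that add atoms: none
Why: Catalytic hydrogenation/hydrogenolysis over Pd/C in acid: the aryl ketone, activated by the para aryloxy group, is reduced to the benzylic alcohol and on to CH2 while both O-benzyl ethers are cleaved; the diaryl ether, the aryl methyl ether and the arene rings are inert to Pd under these conditions.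

**Compound list**
1 | 4-(benzyloxy)-3-hydroxybenzaldehyde | O=Cc1ccc(OCc2ccccc2)c(O)c1 | starting material
2 | (3-methoxybenzyl)triphenylphosphonium chloride | COc1cccc(C[P+](c2ccccc2)(c2ccccc2)c2ccccc2)c1.[Cl-] | starting material
3 | (3-methoxybenzylidene)triphenylphosphorane | COc1cccc(C=P(c2ccccc2)(c2ccccc2)c2ccccc2)c1 | intermediate
4 | 2-(benzyloxy)-5-[2-(3-methoxyphenyl)ethenyl]phenol (E/Z mixture) | COc1cccc(C=Cc2ccc(OCc3ccccc3)c(O)c2)c1 | intermediate
5 | 2-(benzyloxy)-5-[2-(3-methoxyphenyl)ethyl]phenol | COc1cccc(CCc2ccc(OCc3ccccc3)c(O)c2)c1 | intermediate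
6 | trichloroethylene | ClC=C(Cl)Cl | starting material
7 | dichloroacetylene | ClC#CCl | intermediate
8 | 1-(benzyloxy)-2-{[(E)-1,2-dichloroethenyl]oxy}-4-[2-(3-methoxyphenyl)ethyl]benzene | COc1cccc(CCc2ccc(OCc3ccccc3)c(O/C(Cl)=C\Cl)c2)c1 | intermediate
9 | 1-(benzyloxy)-2-[(chloroethynyl)oxy]-4-[2-(3-methoxyphenyl)ethyl]benzene | COc1cccc(CCc2ccc(OCc3ccccc3)c(OC#CCl)c2)c1 | intermediate
10 | lithium 2-{2-(benzyloxy)-5-[2-(3-methoxyphenyl)ethyl]phenoxy}ethynide | COc1cccc(CCc2ccc(OCc3ccccc3)c(OC#C[Li])c2)c1 | intermediate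
11 | 1-(benzyloxy)-2-(ethynyloxy)-4-[2-(3-methoxyphenyl)ethyl]benzene | COc1cccc(CCc2ccc(OCc3ccccc3)c(OC#C)c2)c1 | intermediate
12 | 3-(benzyloxy)benzyl alcohol | OCc1cccc(OCc2ccccc2)c1 | starting material
13 | 1-(benzyloxy)-3-(bromomethyl)benzene | BrCc1cccc(OCc2ccccc2)c1 | intermediate
14 | [3-(benzyloxy)benzyl]zinc bromide | Br[Zn]Cc1cccc(OCc2ccccc2)c1 | intermediate
15 | coumalic acid | O=C(O)C1=COC(=O)C=C1 | starting material
16 | coumalyl chloride | O=C(Cl)C1=COC(=O)C=C1 | intermediate
17 | 5-{[3-(benzyloxy)phenyl]acetyl}-2H-pyran-2-one | O=C(Cc1cccc(OCc2ccccc2)c1)C1=COC(=O)C=C1 | intermediate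
18 | 5-{2-(benzyloxy)-5-[2-(3-methoxyphenyl)ethyl]phenoxy}-7-{[3-(benzyloxy)phenyl]acetyl}-2-oxabicyclo[2.2.2]octa-5,7-dien-3-one (racemic) | O=C1OC2C=C(Oc3cc(CCc4cccc(OC)c4)ccc3OCc5ccccc5)C1C=C2C(=O)Cc6cccc(OCc7ccccc7)c6 | intermediate
19 | 2-[3-(benzyloxy)phenyl]-1-(4-{2-(benzyloxy)-5-[2-(3-methoxyphenyl)ethyl]phenoxy}phenyl)ethan-1-one | COc1cccc(CCc2ccc(OCc3ccccc3)c(Oc4ccc(C(=O)Cc5cccc(OCc6ccccc6)c5)cc4)c2)c1 | intermediate
20 | 2-{4-[2-(3-hydroxyphenyl)ethyl]phenoxy}-4-[2-(3-methoxyphenyl)ethyl]phenol | COc1cccc(CCc2ccc(O)c(Oc3ccc(CCc4cccc(O)c4)cc3)c2)c1 | target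

**Total step count:** 10
**Longest linear sequence:** 6 steps (1, 2, 3, 4, 9, 10)

**Steps most likely to fail**

Step 9 (the labelled step). The ynol ether may oligomerise on heating before it is intercepted, or the addition may take another course (hetero-Diels–Alder onto the enone, or [2+2]), so that ring C does not form cleanly. The fallback uses only known chemistry, sets out from phenol 5 and bromide 13, and comes back to the route at target 20. Phenol 5 and 4-fluorobenzaldehyde (K2CO3, DMF, 130 °C) should give by SNAr 4-{2-(benzyloxy)-5-[2-(3-methoxyphenyl)ethyl]phenoxy}benzaldehyde F1. Bromide 13 and PPh3 in refluxing toluene give [3-(benzyloxy)benzyl]triphenylphosphonium bromide F2, which t-BuOK in THF converts to [3-(benzyloxy)benzylidene]triphenylphosphorane F3. Wittig reaction of F3 with F1 gives the stilbene 1-(benzyloxy)-2-(4-{2-[3-(benzyloxy)phenyl]ethenyl}phenoxy)-4-[2-(3-methoxyphenyl)ethyl]benzene F4 as an E/Z mixture. Hydrogenation of F4 (H2, Pd/C, EtOAc/EtOH, rt) saturates the alkene and cleaves both benzyl ethers to give 20.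

Step 8. Addition of the organozinc to the electrophilic pyrone ring, or enolisation of the product ketone and its condensation with more pyrone, may outrun the acyl coupling. The fallback installs the ketone after the arene is built; it sets out from ynol ether 11 and bromide 13 and comes back at ketone 19. Commercial methyl coumalate and 11 in toluene at 100 °C should give, through the cycloadduct methyl 5-{2-(benzyloxy)-5-[2-(3-methoxyphenyl)ethyl]phenoxy}-3-oxo-2-oxabicyclo[2.2.2]octa-5,7-diene-7-carboxylate F5 and loss of CO2, the ester methyl 4-{2-(benzyloxy)-5-[2-(3-methoxyphenyl)ethyl]phenoxy}benzoate F6. Treatment of F6 with MeNHOMe·HCl and i-PrMgCl (THF, −20 °C) gives the Weinreb amide 4-{2-(benzyloxy)-5-[2-(3-methoxyphenyl)ethyl]phenoxy}-N-methoxy-N-methylbenzamide F7. Bromide 13 and magnesium in Et2O at 0 °C give [3-(benzyloxy)benzyl]magnesium bromide F8, and addition of F8 to F7 (THF, 0 °C, then aqueous acid) gives 19.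

Step 10. The hydrogenation may stall at the benzylic alcohol once the benzyl ethers have gone, or the acid may promote side reactions of the electron-rich rings. The fallback separates deoxygenation from debenzylation; it sets out from ketone 19 and comes back at target 20. Wolff–Kishner reduction under Huang–Minlon conditions (N2H4·H2O, KOH, diethylene glycol, 130 then 200 °C) converts 19 through the hydrazone (1-{2-[3-(benzyloxy)phenyl]-1-(4-{2-(benzyloxy)-5-[2-(3-methoxyphenyl)ethyl]phenoxy}phenyl)ethylidene}hydrazine) F9 to 1-(benzyloxy)-2-(4-{2-[3-(benzyloxy)phenyl]ethyl}phenoxy)-4-[2-(3-methoxyphenyl)ethyl]benzene F10; the benzyl ethers are stable to the base. Neutral hydrogenolysis of F10 (H2, Pd/C, EtOAc/EtOH, rt) then gives 20.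

**Further compounds**
F1 | step 9 | 4-{2-(benzyloxy)-5-[2-(3-methoxyphenyl)ethyl]phenoxy}benzaldehyde | COc1cccc(CCc2ccc(OCc3ccccc3)c(Oc4ccc(C=O)cc4)c2)c1
F2 | step 9 | [3-(benzyloxy)benzyl]triphenylphosphonium bromide | [Br-].c1ccc(COc2cccc(C[P+](c3ccccc3)(c3ccccc3)c3ccccc3)c2)cc1
F3 | step 9 | [3-(benzyloxy)benzylidene]triphenylphosphorane | c1ccc(COc2cccc(C=P(c3ccccc3)(c3ccccc3)c3ccccc3)c2)cc1
F4 | step 9 | 1-(benzyloxy)-2-(4-{2-[3-(benzyloxy)phenyl]ethenyl}phenoxy)-4-[2-(3-methoxyphenyl)ethyl]benzene (E/Z mixture) | COc1cccc(CCc2ccc(OCc3ccccc3)c(Oc4ccc(C=Cc5cccc(OCc6ccccc6)c5)cc4)c2)c1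
F5 | step 8 | methyl 5-{2-(benzyloxy)-5-[2-(3-methoxyphenyl)ethyl]phenoxy}-3-oxo-2-oxabicyclo[2.2.2]octa-5,7-diene-7-carboxylate (racemic) | O=C1OC2C=C(Oc3cc(CCc4cccc(OC)c4)ccc3OCc5ccccc5)C1C=C2C(=O)OC
F6 | step 8 | methyl 4-{2-(benzyloxy)-5-[2-(3-methoxyphenyl)ethyl]phenoxy}benzoate | COc1cccc(CCc2ccc(OCc3ccccc3)c(Oc4ccc(C(=O)OC)cc4)c2)c1
F7 | step 8 | 4-{2-(benzyloxy)-5-[2-(3-methoxyphenyl)ethyl]phenoxy}-N-methoxy-N-methylbenzamide | COc1cccc(CCc2ccc(OCc3ccccc3)c(Oc4ccc(C(=O)N(C)OC)cc4)c2)c1
F8 | step 8 | [3-(benzyloxy)benzyl]magnesium bromide | Br[Mg]Cc1cccc(OCc2ccccc2)c1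
F9 | step 10 | (1-{2-[3-(benzyloxy)phenyl]-1-(4-{2-(benzyloxy)-5-[2-(3-methoxyphenyl)ethyl]phenoxy}phenyl)ethylidene}hydrazine) | COc1cccc(CCc2ccc(OCc3ccccc3)c(Oc4ccc(C(=NN)Cc5cccc(OCc6ccccc6)c5)cc4)c2)c1
F10 | step 10 | 1-(benzyloxy)-2-(4-{2-[3-(benzyloxy)phenyl]ethyl}phenoxy)-4-[2-(3-methoxyphenyl)ethyl]benzene | COc1cccc(CCc2ccc(OCc3ccccc3)c(Oc4ccc(CCc5cccc(OCc6ccccc6)c5)cc4)c2)c1
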